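The cyclopentane ring (C1, C2, C3, C3a, C8a in azulene numbering; C3 carries the side chain, C8a the angular methyl) is cut into the three-carbon unit C3–C3a–C8a and the bare ethano bridge C1–C2. One ketyl radical-relay [3+2] cycloaddition of phenyl vinyl sulfone to an enantiopure acetylcyclopropane fused cis to the seven-membered ring forges C1–C8a and C2–C3. Because the tertiary ring radical adds anti to the cyclopropane remnant, the cis-bicyclo[5.1.0]octane becomes the trans-hydroazulene with its quaternary centre. Sulfinate loss in the same flask leaves an enone that hydrogenation turns into the C3 stereocentre. The cyclopropane comes from a tethered carbene addition.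

Key step: step 7

Remark: the hydroazulene is numbered as azulene (C8a bears the methyl group, C3 the side chain, C7 the ring oxygen); the carbinol centre made in step 1 serves only to relay chirality to the ring fusion and is re-set in step 16.

Step 1
Reactants: 1 hex-5-enal
Product: 2 (S)-2-methylnona-1,8-dien-4-ol
Conditions: (R)-BINOL (10 mol%), Ti(OiPr)4 (10 mol%), 4 Å MS, CH2Cl2, −20 °C; aq NaHCO3
Reagents that add atoms: tributyl(2-methylallyl)stannane, C=C(C)C[Sn](CCCC)(CCCC)CCCC
Why: Keck asymmetric methallylation; the (R)-ligand should direct the stannane to the Re face of the aldehyde and so give the (S)-carbinol.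

Step 2
Reactants: 2 (S)-2-methylnona-1,8-dien-4-ol
Product: 3 (S)-3-methylcyclohept-3-en-1-ol
Conditions: second-generation Grubbs catalyst (5 mol%), CH2Cl2 (5 mM), 40 °C
Reagents that add atoms: none
Why: Ring-closing metathesis between the monosubstituted and the 1,1-disubstituted alkene should close the trisubstituted cycloheptene with loss of ethene; the free alcohol is tolerated.

Step 3
Reactants: 3 (S)-3-methylcyclohept-3-en-1-ol
Product: 5 (S)-3-methylcyclohept-3-en-1-yl 2-diazoacetate, via tosylhydrazone ester 4 (not isolated)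
Conditions: TsNHN=CHCOCl, PhNMe2, CH2Cl2, 0 °C; then Et3N, 0 °C to rt
Reagents that add atoms: 2-(tosylhydrazono)acetyl chloride, Cc1ccc(cc1)S(=O)(=O)NN=CC(Cl)=O
Why: Acylation of the alcohol followed by base-induced loss of sulfinate from the tosylhydrazone (Bamford–Stevens-type diazo formation) should give the diazoacetate without touching the alkene.

Step 4
Reactants: 5 (S)-3-methylcyclohept-3-en-1-yl 2-diazoacetate
Product: 6 1-methyl-7-oxatricyclo[4.3.1.0(2,9)]decan-8-one (lactone oxygen and cyclopropane carbon on the same face of the seven-membered ring)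
Conditions: Rh2(OAc)4 (1 mol%), CH2Cl2, 40 °C, slow addition of 5
Reagents that add atoms: none
Why: Intramolecular carbenoid cyclopropanation; the short ester tether can deliver the carbene only to the alkene face syn to the C–O bond, so the carbinol centre fixes both ring carbons of the cyclopropane (C3a and the future C8a) as one diastereomer.

Step 5
Reactants: 6 tricyclic lactone
Product: 7 1-(3-hydroxy-1-methylbicyclo[5.1.0]octan-8-yl)ethan-1-one (3-OH cis to the cyclopropane carbon C8)
Conditions: MeLi (1.05 equiv), THF, −78 °C; AcOH quench at −78 °C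
Reagents that add atoms: methyllithium, [Li]C
Why: Mono-addition of an organolithium to a lactone; the lithium lactolate should survive at −78 °C and collapse to the methyl ketone only on quench, so the two carbene-derived carbons become C3 and its acetyl group.

Step 6
Reactants: 7 hydroxy cyclopropyl ketone
Product: 8 1-(3-benzyloxy-1-methylbicyclo[5.1.0]octan-8-yl)ethan-1-one
Conditions: 2-benzyloxy-1-methylpyridinium triflate, MgO, PhCF3, 85 °C
Reagents that add atoms: 2-benzyloxy-1-methylpyridinium triflate, C[n+]1ccccc1OCc1ccccc1.[O-]S(=O)(=O)C(F)(F)F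
Why: Neutral benzyl transfer should protect the alcohol without base (enolisation) or acid (hemiketal or cyclopropane opening); the benzyl ether is chosen because step 8 removes it during the hydrogenation.

Step 7
Reactants: 8 benzyloxy cyclopropyl methyl ketone
Product: 10 1-(7-benzyloxy-8a-methyl-1,3a,4,5,6,7,8,8a-octahydroazulen-3-yl)ethan-1-one (3a-H trans to 8a-CH3), via sulfonyl ketone 9 (not isolated)
Conditions: phenyl vinyl sulfone (3 equiv), SmI2 (25 mol%), Sm metal (25 mol%), THF, 55 °C; then DBU, rt
Reagents that add atoms: phenyl vinyl sulfone, C=CS(=O)(=O)c1ccccc1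
Why: Divalent samarium reduces the ketone to a ketyl whose cyclopropane opens at the C3–C8a bond to the tertiary C8a radical and a trivalent samarium enolate; the radical adds to the vinyl sulfone (new C8a–C1 bond), the sulfonyl-stabilised radical closes onto the enolate carbon (new C2–C3 bond) and the resulting ketyl returns its electron to the catalyst. The closest known reaction type is the ketyl radical-relay formal [3+2] cycloaddition of cyclopropyl ketones with alkenes, run under the SmI2/Sm conditions used for alkyl cyclopropyl ketones. The cyclopentane closes in 5-exo-trig mode. C8a is set in the intermolecular addition, which should occur anti to the enolate-bearing substituent on C3a and to the cis benzyloxy group, so the cis-fused cyclopropane becomes the trans ring fusion while C3a is untouched; C2 and C3 form as mixtures that the elimination erases. The step needs ring opening towards the tertiary and not the secondary carbon (secured by radical stability) and ring closure faster than reduction of the sulfonyl radical; DBU then expels benzenesulfinate by E1cB to give the enone.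

Step 8
Reactants: 10 benzyloxy enone
Product: 11 1-(7-hydroxy-8a-methyldecahydroazulen-3-yl)ethan-1-one (3-H and 3a-H cis and both trans to 8a-CH3; 7-OH cis to 8a-CH3)
Conditions: H2 (1 atm), Pd(OH)2/C, EtOAc–EtOH, rt
Reagents that add atoms: none
Why: Heterogeneous hydrogenation should add hydrogen to the enone from the face opposite the angular methyl (the face of H-3a), placing the acetyl group cis to the methyl group, and hydrogenolysis cleaves the benzyl ether in the same operation.

Step 9
Reactants: 12 methacrolein
Product: 14 S-tert-butyl (S)-3-hydroxy-4-methylpent-4-enethioate, via silyl ether 13 (not isolated)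
Conditions: (S)-BINOL (20 mol%), Ti(OiPr)4 (20 mol%), 4 Å MS, Et2O, −20 °C; then 1 M HCl, THF
Reagents that add atoms: 1-(tert-butylthio)-1-(trimethylsilyloxy)ethene, C=C(O[Si](C)(C)C)SC(C)(C)C
Why: Catalytic enantioselective Mukaiyama aldol addition; the (S)-ligand should give Si-face attack on the aldehyde and hence the (S)-carbinol, and the silyl ether is cleaved in the acidic work-up.

Step 10
Reactants: 14 hydroxy thioester
Product: 15 S-tert-butyl (S)-3-(tert-butyldimethylsilyloxy)-4-methylpent-4-enethioate
Conditions: TBSCl, imidazole, DMF, rt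
Reagents that add atoms: tert-butyldimethylsilyl chloride, CC(C)(C)[Si](C)(C)Cl
Why: Standard silylation of the secondary allylic alcohol.

Step 11
Reactants: 15 silyloxy thioester
Product: 16 (S)-3-(tert-butyldimethylsilyloxy)-4-methylpent-4-en-1-ol
Conditions: LiBH4, THF–MeOH, 0 °C to rt
Reagents that add atoms: none
Why: Borohydride reduction of the activated thioester to the primary alcohol should leave the silyl ether and the alkene untouched.

Step 12
Reactants: 16 primary alcohol
Product: 17 (S)-(5-bromo-2-methylpent-1-en-3-yloxy)(tert-butyl)dimethylsilane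
Conditions: CBr4, PPh3, CH2Cl2, 0 °C
Reagents that add atoms: carbon tetrabromide, BrC(Br)(Br)Br
Why: Appel bromination converts the primary alcohol into the bromide under neutral conditions.

Step 13
Reactants: 11 hydroxy methyl ketone; 17 bromide
Product: 19 (2S,5S)-5-(tert-butyldimethylsilyloxy)-2-(7-hydroxy-8a-methyldecahydroazulen-3-yl)-6-methylhept-6-en-2-ol, via Grignard reagent 18 (not isolated)
Conditions: 17, Mg, THF, 40 °C; CeCl3, −78 °C; then 11 (pretreated with MeMgBr, 1.0 equiv, −78 °C), −78 to −40 °C; aq NH4Cl
Reagents that add atoms: none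
Why: Grignard formation and transmetalation to the weakly basic organocerium reagent should give clean 1,2-addition to the enolisable ketone; Felkin–Anh attack anti to the ring-fusion carbon C3a is expected to give the (S)-configured tertiary carbinol.

Step 14
Reactants: 19 diol
Product: 20 the corresponding azulen-7-one (C7 ketone; tertiary alcohol and silyl ether unchanged)
Conditions: Dess–Martin periodinane, CH2Cl2, rt
Reagents that add atoms: none
Why: Dess–Martin oxidation of the only secondary alcohol; the tertiary alcohol cannot be oxidised.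

Step 15
Reactants: 20 C7 ketone
Product: 23 the 6-methylidene C7 ketone, via Mannich base 21 (not isolated), via ammonium iodide 22 (not isolated)
Conditions: LDA (2.5 equiv), THF, −78 °C; CH2=NMe2+ I−, to rt; then MeI, CH2Cl2; then DBU
Reagents that add atoms: N,N-dimethylmethyleneiminium iodide, C[N+](C)=C.[I-]
Why: Kinetic deprotonation at C6 (the α-methylene group remote from the quaternary carbon), Mannich reaction and elimination of the quaternised amine should install the exocyclic methylene regioselectively.

Step 16
Reactants: 23 α-methylene ketone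
Product: 24 the (7S)-allylic alcohol (7-OH trans to 8a-CH3)
Conditions: (R)-2-methyl-CBS-oxazaborolidine (1 equiv), catecholborane, toluene, −78 °C; aq NaOH
Reagents that add atoms: none
Why: CBS reduction with catecholborane, which does not hydroborate the alkenes at −78 °C; with the alkenyl carbon as the large group the (R)-oxazaborolidine should deliver hydride to give the (S)-carbinol under reagent control.

Step 17
Reactants: 24 silyl-protected allylic alcohol
Product: 25 (3S,3aS,7S,8aR)-3-[(2S,5S)-2,5-dihydroxy-6-methylhept-6-en-2-yl]-8a-methyl-6-methylidenedecahydroazulen-7-ol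
Conditions: TBAF, THF, rt
Reagents that add atoms: none
Why: Fluoride-mediated desilylation frees the side-chain allylic alcohol.

Step 18
Reactants: 25 triol
Product: 26 (3S,3aS,7S,8aR)-3-[(2S,5S)-5-acetoxy-2-hydroxy-6-methylhept-6-en-2-yl]-8a-methyl-6-methylidenedecahydroazulen-7-yl acetate (target)
Conditions: Ac2O, pyridine, DMAP (cat.), CH2Cl2, 0 °C
Reagents that add atoms: acetic anhydride, CC(=O)OC(C)=O
Why: Acetylation of the two secondary allylic alcohols; the hindered tertiary alcohol should not react under these conditions.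

Compound list
1 | hex-5-enal | C=CCCCC=O | starting material
2 | (S)-2-methylnona-1,8-dien-4-ol | C=CCCC[C@H](O)CC(C)=C | intermediate
3 | (S)-3-methylcyclohept-3-en-1-ol | CC1=CCCC[C@H](O)C1 | intermediate
4 | (S)-3-methylcyclohept-3-en-1-yl 2-(tosylhydrazono)acetate | CC1=CCCC[C@H](OC(=O)C=NNS(=O)(=O)c2ccc(C)cc2)C1 | intermediate
5 | (S)-3-methylcyclohept-3-en-1-yl 2-diazoacetate | CC1=CCCC[C@H](OC(=O)C=[N+]=[N-])C1 | intermediate
6 | 1-methyl-7-oxatricyclo[4.3.1.0(2,9)]decan-8-one | O=C1[C@@H]2[C@@H]3CCC[C@H](O1)C[C@]23C | intermediate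
7 | 1-(3-hydroxy-1-methylbicyclo[5.1.0]octan-8-yl)ethan-1-one | CC(=O)[C@@H]1[C@@H]2CCC[C@H](O)C[C@]12C | intermediate
8 | 1-(3-benzyloxy-1-methylbicyclo[5.1.0]octan-8-yl)ethan-1-one | CC(=O)[C@@H]1[C@@H]2CCC[C@H](OCc3ccccc3)C[C@]12C | intermediate
9 | 1-[7-benzyloxy-8a-methyl-2-(phenylsulfonyl)decahydroazulen-3-yl]ethan-1-one (epimers at C2 and C3) | CC(=O)C1C(S(=O)(=O)c3ccccc3)C[C@]2(C)C[C@@H](OCc4ccccc4)CCC[C@@H]12 | intermediate
10 | 1-(7-benzyloxy-8a-methyl-1,3a,4,5,6,7,8,8a-octahydroazulen-3-yl)ethan-1-one | CC(=O)C1=CC[C@]2(C)C[C@@H](OCc3ccccc3)CCC[C@@H]12 | intermediate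
11 | 1-(7-hydroxy-8a-methyldecahydroazulen-3-yl)ethan-1-one | CC(=O)[C@H]1CC[C@]2(C)C[C@@H](O)CCC[C@@H]12 | intermediate
12 | methacrolein | CC(=C)C=O | starting material
13 | S-tert-butyl (S)-4-methyl-3-(trimethylsilyloxy)pent-4-enethioate | C=C(C)[C@H](CC(=O)SC(C)(C)C)O[Si](C)(C)C | intermediate
14 | S-tert-butyl (S)-3-hydroxy-4-methylpent-4-enethioate | C=C(C)[C@H](CC(=O)SC(C)(C)C)O | intermediate
15 | S-tert-butyl (S)-3-(tert-butyldimethylsilyloxy)-4-methylpent-4-enethioate | C=C(C)[C@H](CC(=O)SC(C)(C)C)O[Si](C)(C)C(C)(C)C | intermediate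
16 | (S)-3-(tert-butyldimethylsilyloxy)-4-methylpent-4-en-1-ol | C=C(C)[C@H](CCO)O[Si](C)(C)C(C)(C)C | intermediate
17 | (S)-(5-bromo-2-methylpent-1-en-3-yloxy)(tert-butyl)dimethylsilane | C=C(C)[C@H](CCBr)O[Si](C)(C)C(C)(C)C | intermediate
18 | Grignard reagent of 17 | C=C(C)[C@H](CC[Mg]Br)O[Si](C)(C)C(C)(C)C | intermediate
19 | (2S,5S)-5-(tert-butyldimethylsilyloxy)-2-(7-hydroxy-8a-methyldecahydroazulen-3-yl)-6-methylhept-6-en-2-ol | C=C(C)[C@H](CC[C@](C)(O)[C@H]1CC[C@]2(C)C[C@@H](O)CCC[C@@H]12)O[Si](C)(C)C(C)(C)C | intermediate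
20 | C7 ketone of 19 | C=C(C)[C@H](CC[C@](C)(O)[C@H]1CC[C@]2(C)CC(=O)CCC[C@@H]12)O[Si](C)(C)C(C)(C)C | intermediate
21 | 6-(dimethylaminomethyl) ketone (Mannich base) | C=C(C)[C@H](CC[C@](C)(O)[C@H]1CC[C@]2(C)CC(=O)C(CN(C)C)CC[C@@H]12)O[Si](C)(C)C(C)(C)C | intermediate
22 | trimethylammonium iodide of 21 | C=C(C)[C@H](CC[C@](C)(O)[C@H]1CC[C@]2(C)CC(=O)C(C[N+](C)(C)C)CC[C@@H]12)O[Si](C)(C)C(C)(C)C.[I-] | intermediate
23 | 6-methylidene C7 ketone | C=C(C)[C@H](CC[C@](C)(O)[C@H]1CC[C@]2(C)CC(=O)C(=C)CC[C@@H]12)O[Si](C)(C)C(C)(C)C | intermediate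
24 | (7S)-allylic alcohol with side-chain silyl ether | C=C(C)[C@H](CC[C@](C)(O)[C@H]1CC[C@]2(C)C[C@H](O)C(=C)CC[C@@H]12)O[Si](C)(C)C(C)(C)C | intermediate
25 | triol | C=C(C)[C@H](CC[C@](C)(O)[C@H]1CC[C@]2(C)C[C@H](O)C(=C)CC[C@@H]12)O | intermediate
26 | (3S,3aS,7S,8aR)-3-[(2S,5S)-5-acetoxy-2-hydroxy-6-methylhept-6-en-2-yl]-8a-methyl-6-methylidenedecahydroazulen-7-yl acetate | C=C(C)[C@H](CC[C@](C)(O)[C@H]1CC[C@]2(C)C[C@H](OC(C)=O)C(=C)CC[C@@H]12)OC(C)=O | target

Total step count: 18. Longest linear sequence: 14 steps (steps 1–8 and 13–18); steps 9–12 build the side-chain bromide.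

Steps most likely to fail

Step 7. The relay may stop early: the ring-opened samarium enolate may be protonated, the sulfonyl-stabilised radical may be reduced before the 5-exo closure, or the vinyl sulfone may be consumed by direct reduction. The fallback makes the same two bonds by the thiyl-radical-catalysed [3+2] cycloaddition of a vinylcyclopropane, which needs no ketyl. It sets out from lactone 6. DIBAL-H (CH2Cl2, −78 °C) would give the lactol F1. Wittig methylenation (Ph3P=CH2, THF) would give the vinylcyclopropane alcohol F2, and benzylation as in step 6 the benzyl ether F3. PhSSPh (cat.), AIBN, hν and phenyl vinyl sulfone in benzene should give the vinylcyclopentane sulfone F4 through the same ring opening, anti addition and 5-exo closure. Wacker oxidation (PdCl2, CuCl, O2, DMF–H2O) of the vinyl group would then return to 9, which DBU converts to 10.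

Step 4. Carbene dimerisation or insertion into the C–H bonds next to the ester-bearing carbon may outrun cyclopropanation, because the alkene has to be reached across the ring. The fallback uses the more stabilised keto carbenoid and sets out from alcohol 3. 2,2,6-Trimethyl-4H-1,3-dioxin-4-one (xylene, 140 °C) would give the acetoacetate F5, and diazo transfer (4-acetamidobenzenesulfonyl azide, Et3N, MeCN) the diazoacetoacetate F6. Cu(acac)2 in toluene at 110 °C should give the acetyl lactone F7, and retro-Claisen deacetylation (K2CO3, MeOH, 0 °C) would come back to 6.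

Step 16. The facial preference of the catalyst may oppose the intrinsic bias of the ring (hydride delivery anti to the angular methyl), which would erode the diastereoselectivity at C7. The fallback accepts substrate control and inverts afterwards; it sets out from 23. Luche reduction (NaBH4, CeCl3·7H2O, MeOH, −78 °C) should give the 7-epimeric allylic alcohol F8. Mitsunobu inversion (4-nitrobenzoic acid, PPh3, DIAD, THF) would give the 4-nitrobenzoate F9, and methanolysis (K2CO3, MeOH) would come back to 24.

Further compounds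
F1 | step 7 | 1-methyl-7-oxatricyclo[4.3.1.0(2,9)]decan-8-ol (lactol) | OC1[C@@H]2[C@@H]3CCC[C@H](O1)C[C@]23C
F2 | step 7 | 1-methyl-8-vinylbicyclo[5.1.0]octan-3-ol | C=C[C@@H]1[C@@H]2CCC[C@H](O)C[C@]12C
F3 | step 7 | 3-benzyloxy-1-methyl-8-vinylbicyclo[5.1.0]octane | C=C[C@@H]1[C@@H]2CCC[C@H](OCc3ccccc3)C[C@]12C
F4 | step 7 | 7-benzyloxy-8a-methyl-2-(phenylsulfonyl)-3-vinyldecahydroazulene | C=CC1C(S(=O)(=O)c3ccccc3)C[C@]2(C)C[C@@H](OCc4ccccc4)CCC[C@@H]12
F5 | step 4 | (S)-3-methylcyclohept-3-en-1-yl 3-oxobutanoate | CC1=CCCC[C@H](OC(=O)CC(C)=O)C1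
F6 | step 4 | (S)-3-methylcyclohept-3-en-1-yl 2-diazo-3-oxobutanoate | CC1=CCCC[C@H](OC(=O)C(=[N+]=[N-])C(C)=O)C1
F7 | step 4 | 9-acetyl-1-methyl-7-oxatricyclo[4.3.1.0(2,9)]decan-8-one | O=C1[C@]2(C(C)=O)[C@@H]3CCC[C@H](O1)C[C@]23C
F8 | step 16 | 7-epimer of 24 | C=C(C)[C@H](CC[C@](C)(O)[C@H]1CC[C@]2(C)C[C@@H](O)C(=C)CC[C@@H]12)O[Si](C)(C)C(C)(C)C
F9 | step 16 | 4-nitrobenzoate of 24 | C=C(C)[C@H](CC[C@](C)(O)[C@H]1CC[C@]2(C)C[C@H](OC(=O)c3ccc(cc3)[N+](=O)[O-])C(=C)CC[C@@H]12)O[Si](C)(C)C(C)(C)C
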